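**Plan**

1. Cuts: the C6 acetate and the C5(=O)–C6 acyloin go back to a cyclic silyl enol ether; the ring bond C5–C6 (ketone carbon to acetoxy carbon) goes back to a 2-silyloxy-1,7-diene (ring-closing metathesis); C1–C2 is cut by allylboration between a dienylboronate (C6, C1, C7–C11) and (2Z)-3-methyl-4-oxopent-2-enal (C2–C5, from 2,3-dimethylfuran); the dienylboronate comes from an alkyne by enyne cross-metathesis.
2. Forward order: side-chain alkyne (C7–C11, first tiglate) → dienylboronate → union with the furan-derived unit (temporary five-membered hemiketal ring) → C3–C4 epoxide → open-chain epoxy methyl ketone with second tiglate → silyl enol ether → the only carbocycle, closed last → acyloin → acetate.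
3. Enabling feature: C5 (C=O) and C6 (CH–OAc) of the cyclohexanone are an acyloin, that is an oxidised enol ether C5(OSi)=C6H; the cis-fused C3–C4 epoxide with quaternary C4 holds C5 and the C2–C1 arm on one side, so C5 and C6 are the ends of a pre-folded 1,7-diene.
4. Stereochemistry: C8 by Noyori transfer hydrogenation; C10 by Shi epoxidation; C2 by the chiral phosphoric acid and C1 by the E-boronate chair in the allylboration; C3/C4 by hydroxyl-directed epoxidation inside the temporary ring; C6 by substrate-controlled Rubottom oxidation.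
5. No protecting groups: both tiglates are final esters; the helpers are the hemiketal ring (opened in step 11) and the silyl group on the C5 oxygen (removed in step 14).

Key step: step 13

**Remarks**

- Locants follow the target: ring C1 (bears the side chain), C2 (O-tigloyl), C3–C4 (epoxide, C4 bears CH3), C5 (C=O), C6 (OAc); side chain C7 (=C14H2), C8 (O-tigloyl), C9 (CH2), C10–C11 (epoxide, C11 bears two CH3).
- Tigloyl = (2E)-2-methylbut-2-enoyl. Sc = –C7(=C14H2)–C8H(O-tigloyl)–C9H2–C10H(–O–)C11(CH3)2 with 8S,10R.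
- CIP descriptors are given in these locants and can change between compounds without a change in spatial arrangement.
- Assumption: the three chiral catalysts induce in the sense of their accepted models; if a sense proved opposite, the enantiomeric catalyst would be used.

**Route**

Step 1
Reactants: 1 4-methylpent-3-enoic acid
Product: 2 N-methoxy-N,4-dimethylpent-3-enamide
Conditions: 1,1'-carbonyldiimidazole, CH2Cl2, rt; then MeNH(OMe)·HCl, rt
Reagents that add atoms: N,O-dimethylhydroxylamine hydrochloride, CNOC.Cl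
Why: Weinreb amide formation through the acyl imidazole runs under near-neutral conditions that should leave the β,γ-alkene in place.

Step 2
Reactants: 2 N-methoxy-N,4-dimethylpent-3-enamide; 3 ethynyltrimethylsilane
Product: 4 6-methyl-1-(trimethylsilyl)hept-5-en-1-yn-3-one
Conditions: 3, n-BuLi, THF, −78 °C; then 2, −78 to −20 °C; aq. NH4Cl
Reagents that add atoms: none
Why: Acetylide addition to a Weinreb amide stops at the chelated tetrahedral adduct, so the ynone should form without over-addition.

Step 3
Reactants: 4 6-methyl-1-(trimethylsilyl)hept-5-en-1-yn-3-one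
Product: 5 (3S)-6-methyl-1-(trimethylsilyl)hept-5-en-1-yn-3-ol
Conditions: RuCl[(S,S)-TsDPEN](p-cymene) (1 mol%), i-PrOH, rt
Reagents that add atoms: none
Why: Noyori asymmetric transfer hydrogenation of an alkynyl ketone delivers hydride and proton through the six-membered bifunctional transition state, and the (S,S)-catalyst is expected to give the (S)-carbinol (C8).

Step 4
Reactants: 5 (3S)-6-methyl-1-(trimethylsilyl)hept-5-en-1-yn-3-ol
Product: 6 (3S)-6-methylhept-5-en-1-yn-3-ol
Conditions: K2CO3 (cat.), MeOH, rt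
Reagents that add atoms: none
Why: Base-catalysed methanolysis of the C(sp)–Si bond frees the terminal alkyne without touching the carbinol centre.

Step 5
Reactants: 6 (3S)-6-methylhept-5-en-1-yn-3-ol; 7 (2E)-2-methylbut-2-enoyl chloride
Product: 8 (3S)-6-methylhept-5-en-1-yn-3-yl (2E)-2-methylbut-2-enoate
Conditions: Et3N, DMAP (cat.), CH2Cl2, 0 °C to rt
Reagents that add atoms: none
Why: DMAP-catalysed acylation installs the C8 tiglate as a permanent ester; the E acyl group is the thermodynamically favoured isomer and should not isomerise.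

Step 6
Reactants: 8 (3S)-6-methylhept-5-en-1-yn-3-yl (2E)-2-methylbut-2-enoate
Product: 9 (2S)-1-[(2R)-3,3-dimethyloxiran-2-yl]but-3-yn-2-yl (2E)-2-methylbut-2-enoate
Conditions: D-fructose-derived Shi ketone (30 mol%), KHSO5 (Oxone), K2CO3, Bu4NHSO4, MeCN–CH2(OMe)2–aq. Na2B4O7 buffer, 0 °C
Reagents that add atoms: potassium peroxymonosulfate, [K+].[O-]S(=O)(=O)OO
Why: Shi epoxidation, in which the chiral dioxirane attacks the electron-rich trisubstituted alkene through a spiro transition state (10R expected under reagent control) while the alkyne and the electron-poor tiglate alkene stay untouched.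

Step 7
Reactants: 9 (2S)-1-[(2R)-3,3-dimethyloxiran-2-yl]but-3-yn-2-yl (2E)-2-methylbut-2-enoate; 10 2-allyl-4,4,5,5-tetramethyl-1,3,2-dioxaborolane
Product: 11 (2S,4E)-1-[(2R)-3,3-dimethyloxiran-2-yl]-3-methylidene-6-(4,4,5,5-tetramethyl-1,3,2-dioxaborolan-2-yl)hex-4-en-2-yl (2E)-2-methylbut-2-enoate
Conditions: second-generation Grubbs catalyst RuCl2(=CHPh)(H2IMes)(PCy3) (5 mol%), 10 (3 equiv), CH2Cl2, 40 °C
Reagents that add atoms: none
Why: Enyne cross-metathesis places the CH2B-bearing alkylidene on the former alkyne terminus and the methylidene (C14) on C7, and secondary metathesis with excess 10 should equilibrate the disubstituted C=C to E.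

Step 8
Reactants: 12 2,3-dimethylfuran
Product: 14 (2Z)-3-methyl-4-oxopent-2-enal, via furan 2,3-epoxide 13 (not isolated)
Conditions: dimethyldioxirane (1.0 equiv), acetone, −78 to 0 °C; concentrated cold and used at once
Reagents that add atoms: dimethyldioxirane, CC1(C)OO1
Why: Dioxirane oxidation of a furan gives an epoxide that opens spontaneously to the cis-enedione, so the ring geometry becomes the Z alkene C3=C4 and the unsubstituted α-carbon becomes the aldehyde C2.

Step 9
Reactants: 14 (2Z)-3-methyl-4-oxopent-2-enal; 11 dienylboronate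
Product: 16 (1R,2R)-2,3-dimethyl-5-[C1H(CH=CH2)–Sc]-2,5-dihydrofuran-2-ol (hemiketal; both anomers), via open-chain pinacol borate 15 (not isolated)
Conditions: (S)-TRIP phosphoric acid (5 mol%), 4 Å molecular sieves, toluene, −30 °C; aq. NaHCO3
Reagents that add atoms: none
Why: Chiral phosphoric acid-catalysed allylboration, in which the aldehyde reacts in preference to the ketone through a closed chair with the E γ-substituent equatorial (anti C1/C2), the (S)-acid is expected to direct attack to the Si face (1R,2R), γ-attack leaves the skipped diene, and the cis γ-hydroxy enone freed from borate 15 closes to the hemiketal.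

Step 10
Reactants: 16 hemiketal
Product: 17 (1R,2S,3S,4S)-3,4-epoxide of 16 (epoxide oxygen anti to the C1 substituent; both anomers)
Conditions: VO(acac)2 (5 mol%), t-BuOOH, CH2Cl2, 0 °C
Reagents that add atoms: tert-butyl hydroperoxide, CC(C)(C)OO
Why: Vanadium-catalysed hydroxyl-directed epoxidation, in which only the ring alkene has an allylic OH (the equilibrating anomeric one), oxygen is delivered through the anomer whose OH lies anti to the bulky C2 substituent, and the five-membered ring fixes the cis-epoxide and the cis C2–O/C3–O relationship (3S,4S) that an open-chain allylic alcohol would not give.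

Step 11
Reactants: 17 epoxy hemiketal; 7 (2E)-2-methylbut-2-enoyl chloride
Product: 18 (1R,2S,3S,4S)-CH3C(=O)–C4(CH3)(–O–)C3H–C2H(O-tigloyl)–C1H(CH=CH2)–Sc (open-chain epoxy methyl ketone)
Conditions: Et3N, DMAP, CH2Cl2, 0 °C to rt
Reagents that add atoms: none
Why: DMAP-catalysed acylation traps the secondary C2 hydroxyl of the open-chain tautomer (ring–chain equilibrium under Curtin–Hammett control, the tertiary hemiketal OH being far slower), which unmasks the methyl ketone.

Step 12
Reactants: 18 epoxy methyl ketone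
Product: 20 (1R,2S,3S,4S)-CH2=C5(OSiEt3)–C4(CH3)(–O–)C3H–C2H(O-tigloyl)–C1H(CH=CH2)–Sc, via lithium enolate 19 (not isolated)
Conditions: Et3SiCl, LiN(SiMe3)2, THF, −78 °C
Reagents that add atoms: chlorotriethylsilane, CC[Si](Cl)(CC)CC
Why: Kinetic enolisation of the methyl ketone (its only α-hydrogens, C4 being quaternary) with in-situ O-silylation gives the 2-silyloxy-1-alkene, and the tiglates have no α-hydrogen.

Step 13
Reactants: 20 acyclic triethylsilyl enol ether
Product: 21 (1R,2S,3S,4S)-3,4-epoxy-4-methyl-2-(tigloyloxy)-5-(triethylsilyloxy)-1-Sc-cyclohex-5-ene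
Conditions: second-generation Hoveyda–Grubbs catalyst RuCl2(=CH-C6H4-2-Oi-Pr)(H2IMes) (10 mol%), 1,4-benzoquinone (20 mol%), toluene (5 mM), 80 °C
Reagents that add atoms: none
Why: Ring-closing olefin metathesis, in which the ruthenium alkylidene loads onto the monosubstituted vinyl group (C6), undergoes [2+2] cycloaddition with the 2-silyloxy-1-alkene (C5) and cycloreversion expels ethene to form C5=C6. The closest known reaction type is the ring-closing metathesis of acyclic silyl enol ethers to five- to seven-membered cyclic silyl enol ethers. The six-membered carbocycle closes as an endocyclic trisubstituted enol ether, and the cis-fused C3–C4 epoxide holds C5 and the C2–C1–C6 arm syn, which pre-folds the diene. No stereocentre is formed (C5 and C6 become sp2) and C1–C4, C8 and C10 are untouched. Site selectivity is needed among five C=C bonds: the two terminal partners should react, whereas the C7=C14 methylidene is flanked by two branched carbons, the tiglate alkenes are electron-poor and trisubstituted, the former prenyl alkene is already an epoxide, and benzoquinone suppresses ruthenium hydride migration of the vinyl group across the bis-allylic C1–H. The step fixes the regiochemistry of the acyloin, because oxygen is already on C5 and C6 becomes the nucleophilic enol carbon.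

Step 14
Reactants: 21 cyclic silyl enol ether
Product: 24 (1S,2S,3S,4S,6S)-3,4-epoxy-6-hydroxy-4-methyl-5-oxo-2-(tigloyloxy)-1-Sc-cyclohexane, via silyloxy epoxide 22 (not isolated), via 6-O-triethylsilyl ketone 23 (not isolated)
Conditions: dimethyldioxirane, acetone–CH2Cl2, −78 to −40 °C; then Bu4NF, AcOH, THF, 0 °C
Reagents that add atoms: dimethyldioxirane, CC1(C)OO1
Why: Rubottom oxidation, in which the dioxirane epoxidises the electron-rich enol ether on the face opposite the epoxide oxygen, the C1 side chain and the C2 ester, silyl migration opens the silyloxy epoxide with the new C6–O bond retained, and buffered fluoride frees the hydroxyl (6S, trans to the side chain and also the thermodynamically favoured epimer).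

Step 15
Reactants: 24 α-hydroxy ketone
Product: 25 CNP0407453.3, (1R,2S,3S,4S,6S,8S,10R)
Conditions: Ac2O, pyridine, DMAP (cat.), CH2Cl2, 0 °C
Reagents that add atoms: acetic anhydride, CC(=O)OC(C)=O
Why: DMAP-catalysed acetylation of the secondary α-hydroxy ketone; C6 already has the equatorial, thermodynamically preferred configuration, so the mild base should not change it.

**Compound list**

1 | 4-methylpent-3-enoic acid | CC(C)=CCC(=O)O | starting material
2 | N-methoxy-N,4-dimethylpent-3-enamide | CC(C)=CCC(=O)N(C)OC | intermediate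
3 | ethynyltrimethylsilane | C#C[Si](C)(C)C | starting material
4 | 6-methyl-1-(trimethylsilyl)hept-5-en-1-yn-3-one | CC(C)=CCC(=O)C#C[Si](C)(C)C | intermediate
5 | (3S)-6-methyl-1-(trimethylsilyl)hept-5-en-1-yn-3-ol | C[Si](C)(C)C#C[C@H](CC=C(C)C)O | intermediate
6 | (3S)-6-methylhept-5-en-1-yn-3-ol | C#C[C@H](CC=C(C)C)O | intermediate
7 | (2E)-2-methylbut-2-enoyl chloride (tigloyl chloride) | O=C(Cl)/C(C)=C/C | starting material
8 | (3S)-6-methylhept-5-en-1-yn-3-yl (2E)-2-methylbut-2-enoate | C#C[C@H](CC=C(C)C)OC(=O)/C(C)=C/C | intermediate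
9 | (2S)-1-[(2R)-3,3-dimethyloxiran-2-yl]but-3-yn-2-yl (2E)-2-methylbut-2-enoate | C#C[C@H](C[C@H]1OC1(C)C)OC(=O)/C(C)=C/C | intermediate
10 | 2-allyl-4,4,5,5-tetramethyl-1,3,2-dioxaborolane | C=CCB1OC(C)(C)C(C)(C)O1 | starting material
11 | (2S,4E)-1-[(2R)-3,3-dimethyloxiran-2-yl]-3-methylidene-6-(4,4,5,5-tetramethyl-1,3,2-dioxaborolan-2-yl)hex-4-en-2-yl (2E)-2-methylbut-2-enoate | C=C(/C=C/CB1OC(C)(C)C(C)(C)O1)[C@H](C[C@H]2OC2(C)C)OC(=O)/C(C)=C/C | intermediate
12 | 2,3-dimethylfuran | Cc1occc1C | starting material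
13 | 1,5-dimethyl-2,6-dioxabicyclo[3.1.0]hex-3-ene (furan 2,3-epoxide) | CC12OC=CC1(C)O2 | intermediate
14 | (2Z)-3-methyl-4-oxopent-2-enal | CC(=O)/C(C)=C\C=O | intermediate
15 | (1R,2R,3Z,8S,10R)-CH3C(=O)–C4(CH3)=C3H–C2H(O-Bpin)–C1H(CH=CH2)–Sc (open-chain pinacol borate) | C=C([C@@H](C=C)[C@H](OB1OC(C)(C)C(C)(C)O1)/C=C(C)\C(C)=O)[C@H](C[C@H]2OC2(C)C)OC(=O)/C(C)=C/C | intermediate
16 | (1R,2R,8S,10R)-2,3-dimethyl-5-[C1H(CH=CH2)–Sc]-2,5-dihydrofuran-2-ol (ring O joins C2 and C5; both anomers; ring tautomer of the open (3Z)-hydroxy enone) | C=C([C@@H](C=C)[C@@H]1OC(C)(O)C(C)=C1)[C@H](C[C@H]2OC2(C)C)OC(=O)/C(C)=C/C | intermediate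
17 | (1R,2S,3S,4S,8S,10R)-3,4-epoxide of 16 (both anomers) | C=C([C@@H](C=C)[C@@H]1OC(C)(O)[C@@]3(C)O[C@@H]13)[C@H](C[C@H]2OC2(C)C)OC(=O)/C(C)=C/C | intermediate
18 | (1R,2S,3S,4S,8S,10R)-CH3C(=O)–C4(CH3)(–O–)C3H–C2H(O-tigloyl)–C1H(CH=CH2)–Sc | C=C([C@@H](C=C)[C@H](OC(=O)/C(C)=C/C)[C@@H]2O[C@]2(C)C(C)=O)[C@H](C[C@H]1OC1(C)C)OC(=O)/C(C)=C/C | intermediate
19 | lithium enolate of 18 (C5(OLi)=CH2) | C=C([C@@H](C=C)[C@H](OC(=O)/C(C)=C/C)[C@@H]2O[C@]2(C)C(=C)O[Li])[C@H](C[C@H]1OC1(C)C)OC(=O)/C(C)=C/C | intermediate
20 | triethylsilyl enol ether of 18 (C5(OSiEt3)=CH2), (1R,2S,3S,4S,8S,10R) | C=C([C@@H](C=C)[C@H](OC(=O)/C(C)=C/C)[C@@H]2O[C@]2(C)C(=C)O[Si](CC)(CC)CC)[C@H](C[C@H]1OC1(C)C)OC(=O)/C(C)=C/C | intermediate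
21 | (1R,2S,3S,4S,8S,10R)-3,4-epoxy-4-methyl-2-(tigloyloxy)-5-(triethylsilyloxy)-1-Sc-cyclohex-5-ene | C=C([C@@H]1[C@H](OC(=O)/C(C)=C/C)[C@@H]2O[C@]2(C)C(O[Si](CC)(CC)CC)=C1)[C@H](C[C@H]1OC1(C)C)OC(=O)/C(C)=C/C | intermediate
22 | (1R,2S,3S,4S,5R,6S,8S,10R)-5,6-epoxide of 21 (new epoxide oxygen anti to the 3,4-epoxide oxygen and to the side chain) | C=C([C@@H]1[C@H](OC(=O)/C(C)=C/C)[C@@H]2O[C@]2(C)[C@@]3(O[Si](CC)(CC)CC)O[C@@H]13)[C@H](C[C@H]1OC1(C)C)OC(=O)/C(C)=C/C | intermediate
23 | (1R,2S,3S,4S,6S,8S,10R)-6-O-triethylsilyl ether of 24 | C=C([C@@H]1[C@H](OC(=O)/C(C)=C/C)[C@@H]2O[C@]2(C)C(=O)[C@H]1O[Si](CC)(CC)CC)[C@H](C[C@H]1OC1(C)C)OC(=O)/C(C)=C/C | intermediate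
24 | (1S,2S,3S,4S,6S,8S,10R)-3,4-epoxy-6-hydroxy-4-methyl-5-oxo-2-(tigloyloxy)-1-Sc-cyclohexane | C=C([C@@H]1[C@H](OC(=O)/C(C)=C/C)[C@@H]2O[C@]2(C)C(=O)[C@H]1O)[C@H](C[C@H]1OC1(C)C)OC(=O)/C(C)=C/C | intermediate
25 | CNP0407453.3, (1R,2S,3S,4S,6S,8S,10R)-6-acetoxy-3,4-epoxy-4-methyl-5-oxo-2-(tigloyloxy)-1-Sc-cyclohexane | C=C([C@@H]1[C@H](OC(=O)/C(C)=C/C)[C@@H]2O[C@]2(C)C(=O)[C@H]1OC(C)=O)[C@H](C[C@H]1OC1(C)C)OC(=O)/C(C)=C/C | target

**Step count**

Total step count: 15. Longest linear sequence: 14 steps (steps 1–7 and 9–15).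

**Steps most likely to fail**

1. Step 9. What may go wrong: loss of the anti relationship if Z-boronate is carried in with 11; weak facial control by the acid on this β,β-disubstituted enal; acid-induced Z to E isomerisation of 14; opening of the side-chain epoxide. The fallback sets out from 9 and 14 and returns at 16. Compound 9 is cross-metathesised with allyl chloride (second-generation Grubbs catalyst, CH2Cl2, 40 °C) to the dienyl chloride F1, whose alkene geometry need not be controlled. F1 and 14 are then joined in a Nozaki–Hiyama–Kishi allylation (CrCl2, chiral sulfonamide–oxazoline ligand, Et3N, THF, 0 °C). The allyl species of trivalent chromium equilibrates to its E form and adds through a chair at its γ-carbon, so an E/Z mixture should converge on the anti adduct under ligand control and give 16 after work-up.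

2. Step 10. What may go wrong: dehydration of the hemiketal to an aromatic furan under the Lewis-acidic oxidation; competing oxidation of the C7=C14 alkene; delivery of oxygen to the wrong face. The fallback sets out from 11 and commercial 3-methylfuran-2-carboxylic acid and returns at 17. It carries the C2–C5 unit at the lactone oxidation level, which cannot aromatise. Photo-oxygenation of 3-methylfuran-2-carboxylic acid (O2, rose bengal, visible light, MeOH) should give 5-hydroxy-3-methylfuran-2(5H)-one F2 with loss of CO2. Its open aldehyde form is allylborated with 11 under the conditions of step 9 and lactonises to the butenolide F3. Nucleophilic epoxidation (NaOCl, pyridine, 0 °C) anti to the C2 substituent gives the epoxy lactone F4; the tiglate and the other alkenes should not react. One equivalent of MeLi (THF, −78 °C) adds to the strained lactone carbonyl in preference to the hindered conjugated C8 ester, and the resulting methyl lactol is 17.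

3. Step 13. What may go wrong: slow closure onto the hindered, electron-rich 1,1-disubstituted silyl enol ether next to quaternary C4, with alkene migration, oligomerisation or loss of the silyl group taking over. The fallback sets out from 18 and returns at 25. It closes the same C5–C6 bond between two unhindered monosubstituted alkenes and builds the acyloin afterwards by dihydroxylation.
   - Reduction of 18 (NaBH4, CeCl3·7H2O, MeOH, −40 °C) gives the carbinol F5; both C5 epimers serve.
   - Dehydration with Martin sulfurane Ph2S[OC(CF3)2Ph]2 can only engage the methyl hydrogens and gives the vinyl epoxide F6.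
   - Ring-closing metathesis (second-generation Grubbs catalyst, CH2Cl2, 40 °C) gives the cyclohexene F7.
   - Dihydroxylation (OsO4 cat., N-methylmorpholine N-oxide, acetone–water) on the face opposite the epoxide oxygen and the C1/C2 substituents gives the cis-diol F8.
   - Acetylation of the less hindered C6 hydroxyl (Ac2O, 2,4,6-collidine, −20 °C) gives the monoacetate F9.
   - Dess–Martin oxidation of the C5 carbinol gives 25.

**Further compounds**

F1 | step 9 | (2S)-6-chloro-1-[(2R)-3,3-dimethyloxiran-2-yl]-3-methylidenehex-4-en-2-yl (2E)-2-methylbut-2-enoate (E/Z mixture at C4=C5) | C=C(C=CCCl)[C@H](C[C@H]1OC1(C)C)OC(=O)/C(C)=C/C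
F2 | step 10 | 5-hydroxy-3-methylfuran-2(5H)-one | CC1=CC(O)OC1=O
F3 | step 10 | (1R,2R,8S,10R)-3-methyl-5-[C1H(CH=CH2)–Sc]furan-2(5H)-one (lactone analogue of 16) | C=C([C@@H](C=C)[C@@H]1OC(=O)C(C)=C1)[C@H](C[C@H]2OC2(C)C)OC(=O)/C(C)=C/C
F4 | step 10 | (1R,2S,3S,4S,8S,10R)-3,4-epoxide of F3 (lactone analogue of 17) | C=C([C@@H](C=C)[C@@H]1OC(=O)[C@@]3(C)O[C@@H]13)[C@H](C[C@H]2OC2(C)C)OC(=O)/C(C)=C/C
F5 | step 13 | C5 carbinol from 18 (CH3–C5H(OH)–; both C5 epimers; other centres as in 18) | C=C([C@@H](C=C)[C@H](OC(=O)/C(C)=C/C)[C@@H]2O[C@]2(C)C(C)O)[C@H](C[C@H]1OC1(C)C)OC(=O)/C(C)=C/C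
F6 | step 13 | vinyl epoxide CH2=C5H–C4(CH3)(–O–)C3H–C2H(O-tigloyl)–C1H(CH=CH2)–Sc (centres as in 18) | C=C([C@@H](C=C)[C@H](OC(=O)/C(C)=C/C)[C@@H]2O[C@]2(C)C=C)[C@H](C[C@H]1OC1(C)C)OC(=O)/C(C)=C/C
F7 | step 13 | 3,4-epoxy-4-methyl-2-(tigloyloxy)-1-Sc-cyclohex-5-ene (centres as in 18) | C=C([C@@H]1[C@H](OC(=O)/C(C)=C/C)[C@@H]2O[C@]2(C)C=C1)[C@H](C[C@H]1OC1(C)C)OC(=O)/C(C)=C/C
F8 | step 13 | 5,6-cis-diol of F7 (both hydroxyls anti to the epoxide oxygen and to the side chain) | C=C([C@@H]1[C@H](OC(=O)/C(C)=C/C)[C@@H]2O[C@]2(C)[C@@H](O)[C@H]1O)[C@H](C[C@H]1OC1(C)C)OC(=O)/C(C)=C/C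
F9 | step 13 | 6-O-acetate of F8 (C5 hydroxyl free) | C=C([C@@H]1[C@H](OC(=O)/C(C)=C/C)[C@@H]2O[C@]2(C)[C@@H](O)[C@H]1OC(C)=O)[C@H](C[C@H]1OC1(C)C)OC(=O)/C(C)=C/C
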